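The heptane C3–C4–C5 syn-1,3-diol is pseudo-meso. Guaiacyl ring A and syringyl ring B differ by a single methoxy group, so neither carbinol can be set by substrate bias and each needs external control. Both C–O bonds are therefore carried as C–B bonds, and the chain is cut at C4–C5. An (S)-α-lithiated carbamate (C5 to C7 with ring B) adds to the primary boron of an enantioenriched 1,2-bis(boronic ester) (C1 to C4 with ring A). A 1,2-metallate shift forges C4–C5 and fixes C5, and peroxide then turns both C–B bonds into the diol. The diisopropylcarbamoyl group serves as directing group, leaving group and phenol protection.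

Key step: step 6

Numbering used: the chain runs from C1 (on guaiacyl ring A) to C7 (on syringyl ring B). In this numbering the target is (3S,5R), the syn diol.
Assumption: in step 3 the (R,R)-configured ligand is taken to deliver the (3R)-bis(boronic ester). If the sense of induction is the opposite, the equally accessible (S,S)-ligand is used, and oxidation of an aliquot to the 1,2-diol settles the assignment.

Step 1
Reactants: 1 4-bromo-2-methoxyphenol
Product: 2 4-bromo-2-methoxyphenyl N,N-diisopropylcarbamate
Conditions: NaH, iPr2NC(O)Cl, THF, 0 °C to reflux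
Reagents that add atoms: N,N-diisopropylcarbamoyl chloride, CC(C)N(C(C)C)C(=O)Cl
Why: O-acylation of the sodium phenoxide by the carbamoyl chloride (carbamate formation) installs a phenol protecting group that is inert to Grignard reagents, boron chemistry, base and peroxide.

Step 2
Reactants: 2 4-bromo-2-methoxyphenyl N,N-diisopropylcarbamate, 3 but-3-en-1-ylmagnesium bromide
Product: 4 4-(but-3-en-1-yl)-2-methoxyphenyl N,N-diisopropylcarbamate
Conditions: Pd(dppf)Cl2 (3 mol %), THF, 50 °C
Reagents that add atoms: none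
Why: In this Kumada–Corriu cross-coupling, zerovalent palladium inserts into the C–Br bond, the wide-bite-angle dppf ligand makes reductive elimination outrun β-hydride elimination, and the hindered carbamate ignores the Grignard reagent.

Step 3
Reactants: 4 4-(but-3-en-1-yl)-2-methoxyphenyl N,N-diisopropylcarbamate
Product: 5 4-[(3R)-3,4-bis(pinacolatoboryl)butyl]-2-methoxyphenyl N,N-diisopropylcarbamate
Conditions: Pt(dba)3 (1 mol %), (R,R)-TADDOL-derived phenylphosphonite with 3,5-diisopropylphenyl groups (1.2 mol %), B2pin2, THF, 60 °C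
Reagents that add atoms: bis(pinacolato)diboron, CC1(C)OB(OC1(C)C)B1OC(C)(C)C(C)(C)O1
Why: In this platinum-catalysed enantioselective syn-diboration of a monosubstituted alkene, B–B oxidative addition, face-selective olefin insertion steered by the chiral phosphonite and reductive elimination set C3 as a C–B bond under catalyst control.

Step 4
Reactants: 6 4-allyl-2,6-dimethoxyphenol
Product: 8 4-(3-hydroxypropyl)-2,6-dimethoxyphenol, via bis(9-BBN) adduct 7 (not isolated)
Conditions: 9-BBN (2.2 equiv), THF, 0 °C to rt; then NaOH, H2O2, 0 °C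
Reagents that add atoms: hydrogen peroxide, OO
Why: Anti-Markovnikov hydroboration with bulky 9-BBN places boron on the terminal carbon (one equivalent is spent on the phenol O–H), and alkaline peroxide oxidation returns the phenol and gives the primary alcohol without forming a stereocentre.

Step 5
Reactants: 8 4-(3-hydroxypropyl)-2,6-dimethoxyphenol
Product: 9 3-[4-(N,N-diisopropylcarbamoyloxy)-3,5-dimethoxyphenyl]propyl N,N-diisopropylcarbamate
Conditions: NaH (2.5 equiv), iPr2NC(O)Cl (2.5 equiv), THF, 0 °C to reflux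
Reagents that add atoms: N,N-diisopropylcarbamoyl chloride, CC(C)N(C(C)C)C(=O)Cl
Why: Double O-carbamoylation of the disodium salt installs in one operation the directing and leaving group on the primary alcohol and the protecting group on the doubly flanked phenol.

Step 6
Reactants: 9 3-[4-(N,N-diisopropylcarbamoyloxy)-3,5-dimethoxyphenyl]propyl N,N-diisopropylcarbamate, 5 4-[(3R)-3,4-bis(pinacolatoboryl)butyl]-2-methoxyphenyl N,N-diisopropylcarbamate
Product: 13 (3S,5R)-1-[4-(N,N-diisopropylcarbamoyloxy)-3-methoxyphenyl]-7-[4-(N,N-diisopropylcarbamoyloxy)-3,5-dimethoxyphenyl]heptane-3,5-diol, via lithiated carbamate 10 (not isolated), via boronate complex 11 (not isolated), via 1,3-bis(boronic ester) 12 (not isolated)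
Conditions: sBuLi (1.05 equiv), (–)-sparteine (1.1 equiv), Et2O, –78 °C; 5 (1.1 equiv), –78 °C; MgBr2·OEt2, –78 °C to reflux; then NaOH, H2O2, THF/H2O, 0 °C to rt
Reagents that add atoms: hydrogen peroxide, OO
Why: sBuLi/(–)-sparteine removes the pro-S proton next to the alkyl carbamate oxygen of 9 and gives the configurationally stable (S)-organolithium 10, which adds with retention to the less hindered primary boron of 5 to form boronate complex 11. On warming with MgBr2·OEt2 the C4 methylene migrates from boron to C5 antiperiplanar to the departing carbamate (stereospecific 1,2-metallate rearrangement with inversion at C5), which forms the C4–C5 bond and gives 12, and alkaline peroxide then replaces both C–B bonds by C–O bonds with retention. The closest known reaction type is the lithiation–borylation homologation of 1,2-bis(boronic esters) at the primary boron followed by oxidation to 1,3-diols, and no ring is closed. C5 (R in 13) is controlled by the reagent, that is by (–)-sparteine, and C3 (S in 13) is carried unchanged from 5, so the syn relation follows from pairing two independently set centres and the mismatched minor enantiomers should end up in the separable anti diol. Site selectivity between the two boron atoms is needed and rests on the steric difference between CH2–B and CH–B. Chemoselective lithiation is also needed and is secured because both positions ortho to the aryl carbamate of ring B bear methoxy groups, which shuts off ortho-metalation and anionic Fries rearrangement, while ring A meets only the preformed carbenoid at –78 °C.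

Step 7
Reactants: 13 (3S,5R)-1-[4-(N,N-diisopropylcarbamoyloxy)-3-methoxyphenyl]-7-[4-(N,N-diisopropylcarbamoyloxy)-3,5-dimethoxyphenyl]heptane-3,5-diol
Product: 14 (3S,5R)-1-(4-hydroxy-3-methoxyphenyl)-7-(4-hydroxy-3,5-dimethoxyphenyl)heptane-3,5-diol (CNP0317264.2)
Conditions: LiAlH4 (excess), THF, 0 °C to reflux; aq. KHSO4 work-up
Reagents that add atoms: none
Why: Hydride addition to both carbamate carbonyl groups expels the phenoxides (reductive carbamate cleavage), while the two carbinol centres sit as alkoxides and are not touched.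

Compound list
1 | 4-bromo-2-methoxyphenol | COc1cc(Br)ccc1O | starting material
2 | 4-bromo-2-methoxyphenyl N,N-diisopropylcarbamate | COc1cc(Br)ccc1OC(=O)N(C(C)C)C(C)C | intermediate
3 | but-3-en-1-ylmagnesium bromide | C=CCC[Mg]Br | starting material
4 | 4-(but-3-en-1-yl)-2-methoxyphenyl N,N-diisopropylcarbamate | COc1cc(CCC=C)ccc1OC(=O)N(C(C)C)C(C)C | intermediate
5 | 4-[(3R)-3,4-bis(pinacolatoboryl)butyl]-2-methoxyphenyl N,N-diisopropylcarbamate | COc1cc(CC[C@H](B2OC(C)(C)C(C)(C)O2)CB2OC(C)(C)C(C)(C)O2)ccc1OC(=O)N(C(C)C)C(C)C | intermediate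
6 | 4-allyl-2,6-dimethoxyphenol | C=CCc1cc(OC)c(O)c(OC)c1 | starting material
7 | bis(9-BBN) adduct of 6 (B-aryloxy and terminal B-alkyl 9-borabicyclo[3.3.1]nonane) | COc1cc(CCCB2C3CCCC2CCC3)cc(OC)c1OB1C2CCCC1CCC2 | intermediate
8 | 4-(3-hydroxypropyl)-2,6-dimethoxyphenol | COc1cc(CCCO)cc(OC)c1O | intermediate
9 | 3-[4-(N,N-diisopropylcarbamoyloxy)-3,5-dimethoxyphenyl]propyl N,N-diisopropylcarbamate | COc1cc(CCCOC(=O)N(C(C)C)C(C)C)cc(OC)c1OC(=O)N(C(C)C)C(C)C | intermediate
10 | (S)-1-lithio derivative of 9 at the O-bearing carbon of the propyl chain, bound to (–)-sparteine (ligand not drawn) | CC(C)N(C(C)C)C(=O)O[C@@H]([Li])CCc1cc(OC)c(OC(=O)N(C(C)C)C(C)C)c(OC)c1 | intermediate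
11 | lithium boronate complex: primary boron of 5 bound to the (S)-carbamoyloxy carbon of 10 | [Li+].COc1cc(CC[C@H](B2OC(C)(C)C(C)(C)O2)C[B-]3(OC(C)(C)C(C)(C)O3)[C@H](OC(=O)N(C(C)C)C(C)C)CCc2cc(OC)c(OC(=O)N(C(C)C)C(C)C)c(OC)c2)ccc1OC(=O)N(C(C)C)C(C)C | intermediate
12 | (3S,5R)-3,5-bis(pinacolatoboryl)heptane bearing the ring A aryl carbamate at C1 and the ring B aryl carbamate at C7 | COc1cc(CC[C@H](B2OC(C)(C)C(C)(C)O2)C[C@H](B2OC(C)(C)C(C)(C)O2)CCc2cc(OC)c(OC(=O)N(C(C)C)C(C)C)c(OC)c2)ccc1OC(=O)N(C(C)C)C(C)C | intermediate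
13 | (3S,5R)-1-[4-(N,N-diisopropylcarbamoyloxy)-3-methoxyphenyl]-7-[4-(N,N-diisopropylcarbamoyloxy)-3,5-dimethoxyphenyl]heptane-3,5-diol | COc1cc(CC[C@H](O)C[C@H](O)CCc2cc(OC)c(OC(=O)N(C(C)C)C(C)C)c(OC)c2)ccc1OC(=O)N(C(C)C)C(C)C | intermediate
14 | (3S,5R)-1-(4-hydroxy-3-methoxyphenyl)-7-(4-hydroxy-3,5-dimethoxyphenyl)heptane-3,5-diol | COc1cc(CC[C@H](O)C[C@H](O)CCc2cc(OC)c(O)c(OC)c2)ccc1O | target

Total step count: 7.
Longest linear sequence: 5 steps (1, 2, 3, 6, 7). The second branch (4, 5) joins at step 6.

Steps most likely to fail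

**Step 6.** Three things may go wrong: incomplete or unselective lithiation of 9, attack of the carbenoid at the secondary boron, or a sluggish 1,2-migration.
- The fallback sets out from 5 and 8 and comes back at 13. It makes the same C4–C5 bond by opening a terminal epoxide with a lithiated dithiane.
- Ring A partner: 5 is oxidised (NaOH, H2O2) to the (S)-1,2-diol F1. This is sulfonylated at the primary hydroxyl (TsCl, Et3N, cat. Bu2SnO) to the monotosylate F2, which is closed with K2CO3/MeOH to the (S)-epoxide F3 with C3 untouched.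
- Ring B partner: 8 is carbamoylated at the phenoxide only (K2CO3, iPr2NC(O)Cl, MeCN) to the aryl carbamate alcohol F4. This is oxidised with Dess–Martin periodinane to the aldehyde F5 and converted with propane-1,3-dithiol/BF3·OEt2 into the dithiane F6.
- Union and finish: F6 is lithiated (nBuLi, THF, –30 °C) and opens F3 at its terminal carbon to give the hydroxy dithiane F7. MeI/CaCO3 in aqueous MeCN unmasks the β-hydroxy ketone F8. Narasaka–Prasad reduction (Et2BOMe, NaBH4, THF/MeOH, –78 °C) then delivers hydride to the boron chelate and gives the syn diol 13.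

**Step 3.** Facial selectivity in the olefin insertion may be poor, or the bis(boronic ester) may erode on purification.
- The fallback sets out from 4 and comes back at 5. It sets C3 by asymmetric hydrogenation instead of diboration of the alkene.
- Lemieux–Johnson cleavage of 4 (cat. OsO4, NaIO4, 2,6-lutidine) gives the aldehyde F9.
- Seyferth–Gilbert homologation with the Ohira–Bestmann reagent (K2CO3, MeOH) gives the terminal alkyne F10.
- Pt(PPh3)4-catalysed syn-diboration with B2pin2 gives the cis-1,2-diborylalkene F11.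
- Enantioselective hydrogenation ([Rh(nbd)2]BF4, Walphos-type ferrocenyl diphosphine, H2) gives 5.

**Step 7.** Hydride attack on the carbamate flanked by two methoxy groups may be incomplete, and aluminium alkoxide–phenoxide aggregates may precipitate and stall the reduction.
- The fallback sets out from 13 and comes back at 14.
- The diol is masked with 2,2-dimethoxypropane/PPTS as the syn-acetonide F12.
- With no free hydroxyl left, both aryl carbamates are cleaved with Cp2Zr(H)Cl (THF, rt) to the bis-phenol acetonide F13.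
- Aqueous acetic acid removes the acetonide to give 14.

Further compounds
F1 | step 6 | 4-[(3S)-3,4-dihydroxybutyl]-2-methoxyphenyl N,N-diisopropylcarbamate | COc1cc(CC[C@H](O)CO)ccc1OC(=O)N(C(C)C)C(C)C
F2 | step 6 | 4-[(3S)-3-hydroxy-4-(tosyloxy)butyl]-2-methoxyphenyl N,N-diisopropylcarbamate | COc1cc(CC[C@H](O)COS(=O)(=O)c2ccc(C)cc2)ccc1OC(=O)N(C(C)C)C(C)C
F3 | step 6 | 2-methoxy-4-{2-[(2S)-oxiran-2-yl]ethyl}phenyl N,N-diisopropylcarbamate | COc1cc(CC[C@H]2CO2)ccc1OC(=O)N(C(C)C)C(C)C
F4 | step 6 | 4-(3-hydroxypropyl)-2,6-dimethoxyphenyl N,N-diisopropylcarbamate | COc1cc(CCCO)cc(OC)c1OC(=O)N(C(C)C)C(C)C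
F5 | step 6 | 2,6-dimethoxy-4-(3-oxopropyl)phenyl N,N-diisopropylcarbamate | COc1cc(CCC=O)cc(OC)c1OC(=O)N(C(C)C)C(C)C
F6 | step 6 | 4-[2-(1,3-dithian-2-yl)ethyl]-2,6-dimethoxyphenyl N,N-diisopropylcarbamate | COc1cc(CCC2SCCCS2)cc(OC)c1OC(=O)N(C(C)C)C(C)C
F7 | step 6 | (3S)-3-hydroxy-5,5-(propane-1,3-diyldisulfanediyl)heptane bearing both aryl carbamates (hydroxy dithiane) | COc1cc(CC[C@H](O)CC2(CCc3cc(OC)c(OC(=O)N(C(C)C)C(C)C)c(OC)c3)SCCCS2)ccc1OC(=O)N(C(C)C)C(C)C
F8 | step 6 | (3S)-3-hydroxyheptan-5-one bearing both aryl carbamates (β-hydroxy ketone) | COc1cc(CC[C@H](O)CC(=O)CCc2cc(OC)c(OC(=O)N(C(C)C)C(C)C)c(OC)c2)ccc1OC(=O)N(C(C)C)C(C)C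
F9 | step 3 | 2-methoxy-4-(3-oxopropyl)phenyl N,N-diisopropylcarbamate | COc1cc(CCC=O)ccc1OC(=O)N(C(C)C)C(C)C
F10 | step 3 | 4-(but-3-yn-1-yl)-2-methoxyphenyl N,N-diisopropylcarbamate | COc1cc(CCC#C)ccc1OC(=O)N(C(C)C)C(C)C
F11 | step 3 | 4-[3,4-bis(pinacolatoboryl)but-3-en-1-yl]-2-methoxyphenyl N,N-diisopropylcarbamate, both boryl groups on the same side of the double bond | COc1cc(CC/C(B2OC(C)(C)C(C)(C)O2)=C/B2OC(C)(C)C(C)(C)O2)ccc1OC(=O)N(C(C)C)C(C)C
F12 | step 7 | syn-acetonide (cis-4,6-disubstituted 2,2-dimethyl-1,3-dioxane) of 13 | COc1cc(CC[C@H]2C[C@@H](CCc3cc(OC)c(OC(=O)N(C(C)C)C(C)C)c(OC)c3)OC(C)(C)O2)ccc1OC(=O)N(C(C)C)C(C)C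
F13 | step 7 | syn-acetonide of 14 with both phenols free | COc1cc(CC[C@H]2C[C@@H](CCc3cc(OC)c(O)c(OC)c3)OC(C)(C)O2)ccc1O
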